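**Retrosynthetic overview**

1. Target ⇒ aromatisation of ring A as the last step, from a bicyclic enone whose ring A is still at the dihydro-arene level (as the dihydroserrulatene precedes the arene in Nature).
2. Bicyclic enone ⇒ key step, the C4–C10 bond (the biosynthetic 1,10-closure): olefin attack on the Lewis-acid-activated ring-A enone, then two 1,2-hydride shifts (net the biosynthetic 1,3-hydride shift) set C4 and C11 from a (Z)-olefin under control of C1.
3. Monocyclic "bisabolane-type" enone ⇒ Birch reduction of the corresponding benzoate (ring A dearomatised), with the C20 acetate put on at this stage.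
4. Benzoate ⇒ Cu-catalysed asymmetric hydroboration of an α-substituted styrene (sets C1) ⇒ Suzuki coupling of methyl 4-bromo-3-methoxybenzoate with the enol triflate of nerylacetone.
5. Ring order: ring A (bought as arene, then dearomatised) → ring B (cationic C4–C10 closure) → re-aromatisation of ring A.

Assumption: nerylacetone is bought as the pure (5Z)-isomer; positions are cited in serrulatane numbering (C1 bears C20H2OAc, C4 the side chain, C6 the C19 carboxyl, C8 the OH, C9/C10 are the ring-fusion carbons next to C1/C4).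

**Route**

Step 1
Reactants: 1 nerylacetone [(5Z)-6,10-dimethylundeca-5,9-dien-2-one]
Product: 2 (5Z)-6,10-dimethylundeca-1,5,9-trien-2-yl trifluoromethanesulfonate
Conditions: KHMDS, THF, −78 °C; PhNTf2, −78 → 0 °C
Reagents that add atoms: N-phenylbis(trifluoromethanesulfonimide), O=S(=O)(N(c1ccccc1)S(=O)(=O)C(F)(F)F)C(F)(F)F
Why: Kinetic deprotonation of the methyl ketone on the CH3 side and O-triflation (enol triflate formation) give the terminal vinyl triflate; no stereocentre is formed and the Z-olefin is not touched.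

Step 2
Reactants: 3 methyl 4-bromo-3-methoxybenzoate; 2 (5Z)-6,10-dimethylundeca-1,5,9-trien-2-yl trifluoromethanesulfonate
Product: 5 methyl 4-[(5Z)-6,10-dimethylundeca-1,5,9-trien-2-yl]-3-methoxybenzoate, via aryl pinacol boronate 4 (not isolated)
Conditions: B2pin2, Pd(dppf)Cl2 (3 mol %), KOAc, dioxane, 90 °C; then 2, aq. K3PO4, 80 °C
Reagents that add atoms: none
Why: Miyaura borylation of the aryl bromide followed in the same flask by Suzuki–Miyaura coupling with the vinyl triflate gives the α-substituted styrene; no stereocentre is formed.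

Step 3
Reactants: 5 methyl 4-[(5Z)-6,10-dimethylundeca-1,5,9-trien-2-yl]-3-methoxybenzoate
Product: 7 methyl 4-[(2R,5Z)-1-hydroxy-6,10-dimethylundeca-5,9-dien-2-yl]-3-methoxybenzoate, via primary alkyl boronate 6 (not isolated)
Conditions: CuCl/chiral NHC (5 mol %), NaOtBu (20 mol %), B2pin2, MeOH, THF, −30 °C; then NaBO3·4H2O, THF–H2O, rt
Reagents that add atoms: sodium perborate, [Na+].[O-]OB=O
Why: Enantioselective NHC–Cu protoboration (Cu–Bpin adds only to the aryl-activated 1,1-disubstituted alkene, boron to CH2, the benzylic C–Cu bond is protonated with retention) and C–B oxidation give the primary alcohol; C1 is set (R) by the catalyst, whose antipode is chosen accordingly, and the trisubstituted olefins do not react.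

Step 4
Reactants: 7 methyl 4-[(2R,5Z)-1-hydroxy-6,10-dimethylundeca-5,9-dien-2-yl]-3-methoxybenzoate
Product: 9 4-[(2R,5Z)-1-hydroxy-6,10-dimethylundeca-5,9-dien-2-yl]-3-methoxycyclohexa-2,5-diene-1-carboxylic acid (mixture at ring C1/C4), via lithium carboxylate 8 (not isolated)
Conditions: LiOH·H2O, THF/MeOH/H2O, 50 °C; evaporate, dry (PhMe azeotrope); then Li, NH3(l)/THF, t-BuOH, −78 °C; NH4Cl; pH 5 work-up
Reagents that add atoms: lithium hydroxide, [Li+].[OH-]
Why: Saponification and Birch reduction of the benzoate (protonation ipso and para to the carboxylate) dearomatise ring A and leave the meta-methoxy group as an enol ether; isolated trisubstituted olefins and the alkoxide are inert, C1 is retained, and the two new ring sp3 centres are erased later.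

Step 5
Reactants: 9 4-[(2R,5Z)-1-hydroxy-6,10-dimethylundeca-5,9-dien-2-yl]-3-methoxycyclohexa-2,5-diene-1-carboxylic acid
Product: 11 4-[(2R,5Z)-1-acetoxy-6,10-dimethylundeca-5,9-dien-2-yl]-3-oxocyclohex-4-ene-1-carboxylic acid (mixture at ring C1), via acetoxy dienol ether 10 (not isolated)
Conditions: Ac2O, pyridine, DMAP (cat.), CH2Cl2, 0 °C → rt; then 1 M HCl, THF, rt
Reagents that add atoms: acetic anhydride, CC(=O)OC(C)=O; water, O
Why: O-Acetylation of the primary alcohol (the mixed anhydride at CO2H is hydrolysed in the acid stage), then acid hydrolysis of the enol ether and migration of the β,γ double bond into conjugation, give the 2-substituted cyclohex-2-enone with H on the β-carbon (C10); C1 is not on an enolisable path and is retained.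

Step 6
Reactants: 11 4-[(2R,5Z)-1-acetoxy-6,10-dimethylundeca-5,9-dien-2-yl]-3-oxocyclohex-4-ene-1-carboxylic acid
Product: 12 (5R,8S)-5-(acetoxymethyl)-8-[(2S)-6-methylhept-5-en-2-yl]-4-oxo-1,2,3,4,5,6,7,8-octahydronaphthalene-2-carboxylic acid (mixture at C2)
Conditions: Me2AlCl (1.1 equiv), CH2Cl2, −78 °C; then MeAlCl2 (2.5 equiv), −78 → −20 °C; aq. Rochelle salt
Reagents that add atoms: none
Why: Proposed new method: MeAlCl2 turns the ring-A enone into an oxy-allyl cation (the laboratory counterpart of the biosynthetic ring-A allyl cation) and the (Z)-olefin attacks C10 through a chair-like transition state (C1–H eclipses the complexed C8=O to avoid A(1,3) strain, so CH2OAc lies on the face opposite the tether, and the olefin terminus is exo) to give a C11 cation/aluminium enolate zwitterion; two suprafacial 1,2-hydride shifts (H-4 → C11, then H-10 → C4) regenerate the enone, so C4 takes its hydrogen on the CH2OAc face (1,4-trans, 4S) and the Z geometry becomes 11S, while the alkylaluminium chlorides scavenge protons and spare the Δ14 olefin; the closest known reaction type is the alkylaluminium-chloride-induced conjugate addition of alkenes to enones ending in two 1,2-hydride shifts (Snider-type), here made intramolecular and stereodefining.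

Step 7
Reactants: 12 (5R,8S)-5-(acetoxymethyl)-8-[(2S)-6-methylhept-5-en-2-yl]-4-oxo-1,2,3,4,5,6,7,8-octahydronaphthalene-2-carboxylic acid
Product: 13 (5R,8S)-5-(acetoxymethyl)-4-hydroxy-8-[(2S)-6-methylhept-5-en-2-yl]-5,6,7,8-tetrahydronaphthalene-2-carboxylic acid (CNP0176615.1)
Conditions: Pd(TFA)2 (5 mol %), 2-(dimethylamino)pyridine (10 mol %), TsOH (20 mol %), O2 (1 atm), DMSO, 80 °C
Reagents that add atoms: none
Why: Pd(II)-catalysed aerobic dehydrogenation of a cyclohexenone to a phenol (α′-palladation at C7, β-hydride elimination of H-6, tautomerisation of the cross-conjugated dienone) aromatises ring A and erases the C6 epimer mixture; C1, C4 and C11 are not involved, and the acetate, the acid and the trisubstituted olefin should be tolerated.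

**Compound list**

1 | nerylacetone, (5Z)-6,10-dimethylundeca-5,9-dien-2-one | CC(=O)CC/C=C(/C)CCC=C(C)C | starting material
2 | (5Z)-6,10-dimethylundeca-1,5,9-trien-2-yl trifluoromethanesulfonate | C=C(OS(=O)(=O)C(F)(F)F)CC/C=C(/C)CCC=C(C)C | intermediate
3 | methyl 4-bromo-3-methoxybenzoate | COC(=O)c1ccc(Br)c(OC)c1 | starting material
4 | methyl 3-methoxy-4-(4,4,5,5-tetramethyl-1,3,2-dioxaborolan-2-yl)benzoate (not isolated) | COC(=O)c1ccc(B2OC(C)(C)C(C)(C)O2)c(OC)c1 | intermediate
5 | methyl 4-[(5Z)-6,10-dimethylundeca-1,5,9-trien-2-yl]-3-methoxybenzoate | COC(=O)c1ccc(C(=C)CC/C=C(/C)CCC=C(C)C)c(OC)c1 | intermediate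
6 | methyl 4-[(2R,5Z)-6,10-dimethyl-1-(4,4,5,5-tetramethyl-1,3,2-dioxaborolan-2-yl)undeca-5,9-dien-2-yl]-3-methoxybenzoate (not isolated) | CC1(C)OB(C[C@H](CC/C=C(/C)CCC=C(C)C)c2ccc(C(=O)OC)cc2OC)OC1(C)C | intermediate
7 | methyl 4-[(2R,5Z)-1-hydroxy-6,10-dimethylundeca-5,9-dien-2-yl]-3-methoxybenzoate | OC[C@H](CC/C=C(/C)CCC=C(C)C)c1ccc(C(=O)OC)cc1OC | intermediate
8 | 4-[(2R,5Z)-1-hydroxy-6,10-dimethylundeca-5,9-dien-2-yl]-3-methoxybenzoic acid (handled as its lithium salt, not isolated) | OC[C@H](CC/C=C(/C)CCC=C(C)C)c1ccc(C(=O)O)cc1OC | intermediate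
9 | 4-[(2R,5Z)-1-hydroxy-6,10-dimethylundeca-5,9-dien-2-yl]-3-methoxycyclohexa-2,5-diene-1-carboxylic acid (side-chain C2 is R; ring C1 and C4 are mixtures) | OC[C@H](CC/C=C(/C)CCC=C(C)C)C1C=CC(C(=O)O)C=C1OC | intermediate
10 | 4-[(2R,5Z)-1-acetoxy-6,10-dimethylundeca-5,9-dien-2-yl]-3-methoxycyclohexa-2,5-diene-1-carboxylic acid (not isolated; ring C1 and C4 are mixtures) | CC(=O)OC[C@H](CC/C=C(/C)CCC=C(C)C)C1C=CC(C(=O)O)C=C1OC | intermediate
11 | 4-[(2R,5Z)-1-acetoxy-6,10-dimethylundeca-5,9-dien-2-yl]-3-oxocyclohex-4-ene-1-carboxylic acid (ring C1 is a mixture) | CC(=O)OC[C@H](CC/C=C(/C)CCC=C(C)C)C1=CCC(C(=O)O)CC1=O | intermediate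
12 | (5R,8S)-5-(acetoxymethyl)-8-[(2S)-6-methylhept-5-en-2-yl]-4-oxo-1,2,3,4,5,6,7,8-octahydronaphthalene-2-carboxylic acid (C2 is a mixture; 4a,8a double bond) | CC(=O)OC[C@@H]1CC[C@@H]([C@@H](C)CCC=C(C)C)C2=C1C(=O)CC(C(=O)O)C2 | intermediate
13 | (5R,8S)-5-(acetoxymethyl)-4-hydroxy-8-[(2S)-6-methylhept-5-en-2-yl]-5,6,7,8-tetrahydronaphthalene-2-carboxylic acid; (1R,4S,11S)-20-acetoxy-8-hydroxyserrulat-14-en-19-oic acid | CC(=O)OC[C@@H]1CC[C@@H]([C@@H](C)CCC=C(C)C)c2cc(C(=O)O)cc(O)c21 | target

**Step count and risk**

Total step count: 7. Longest linear sequence: 7 steps (1 → 2 → 5 → 7 → 9 → 11 → 12 → 13); the aryl bromide 3 enters in step 2.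

The three steps most likely to fail:

Step 6 (key cyclisation). The aluminium-enolate zwitterion may end by ene-type proton transfer or cyclobutane closure instead of the two hydride shifts, and the C4 cation could be trapped by the Δ14 olefin. The fallback sets out from 11 and comes back at 12. Soft enolisation and silylation of 11 (TBSOTf, Et3N, CH2Cl2, −78 → 0 °C) gives the cross-conjugated silyl dienol ether silyl ester F1. Stoichiometric Tf2NH (CH2Cl2, −78 °C) protonates F1 at C7 to the siloxy-allyl cation. This is a Brønsted-acid-triggered cation–olefin cyclisation in which the partner of the C11 cation is a neutral silyl enol ether, not a basic metal enolate, so the low-barrier exits left are the two 1,2-hydride shifts, which end in an O-silylated enone. Aqueous NaHCO3 work-up removes the silyl groups and gives 12.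

Step 3 (asymmetric protoboration). The ortho-methoxy group and the long α-alkyl chain may erode the enantioselectivity. The fallback sets out from 5 and comes back at 7. Hydroboration with 9-BBN (THF, 0 °C → rt; then NaBO3), which is selective for the 1,1-disubstituted alkene, gives the racemic alcohol F2. Kinetic resolution with Burkholderia cepacia lipase and vinyl acetate (MTBE, rt, run past 50 % conversion) acylates the (S)-enantiomer to the (S)-acetate F3 and leaves (R)-7. Should the enzyme prefer the other enantiomer, the acetate is taken instead and methanolysed with K2CO3/MeOH.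

Step 7 (aromatisation). The acid additive at 80 °C may enolise towards C4 (epimerisation) or the Pd system may attack the olefin. The fallback sets out from 12 and comes back at 13. Kinetic soft enolisation (TBSOTf, Et3N, CH2Cl2, −78 → 0 °C) fixes the α′ regiochemistry in the bis-silyl dienol ether F4. DDQ (2,6-lutidine, CH2Cl2, 0 °C) then abstracts hydride from the CO2-bearing ring carbon and the silyl group is lost, a stoichiometric acid-free dehydrogenation via an isolated silyl enol ether. The resulting dienone tautomerises to the phenol and aqueous work-up cleaves the silyl ester to give 13.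

**Further compounds**

F1 | step 6 | tert-butyldimethylsilyl 4-[(2R,5Z)-1-acetoxy-6,10-dimethylundeca-5,9-dien-2-yl]-3-[(tert-butyldimethylsilyl)oxy]cyclohexa-2,4-diene-1-carboxylate | CC(=O)OC[C@H](CC/C=C(/C)CCC=C(C)C)C1=CCC(C(=O)O[Si](C)(C)C(C)(C)C)C=C1O[Si](C)(C)C(C)(C)C
F2 | step 3 | racemic methyl 4-[(5Z)-1-hydroxy-6,10-dimethylundeca-5,9-dien-2-yl]-3-methoxybenzoate | OCC(CC/C=C(/C)CCC=C(C)C)c1ccc(C(=O)OC)cc1OC
F3 | step 3 | methyl 4-[(2S,5Z)-1-acetoxy-6,10-dimethylundeca-5,9-dien-2-yl]-3-methoxybenzoate | CC(=O)OC[C@@H](CC/C=C(/C)CCC=C(C)C)c1ccc(C(=O)OC)cc1OC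
F4 | step 7 | tert-butyldimethylsilyl (5R,8S)-5-(acetoxymethyl)-4-[(tert-butyldimethylsilyl)oxy]-8-[(2S)-6-methylhept-5-en-2-yl]-1,2,5,6,7,8-hexahydronaphthalene-2-carboxylate | CC(=O)OC[C@@H]1CC[C@@H]([C@@H](C)CCC=C(C)C)C2=C1C(O[Si](C)(C)C(C)(C)C)=CC(C(=O)O[Si](C)(C)C(C)(C)C)C2
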